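In a one-step world with all reacted substrate read as target, the 27% of the blue run at 1.00 min would have become 71.6% at 4.00 min, but the reading there was 50%. So I split each flask into a captured part and a slowly emptying pool, and took target as a share of the captured part.

the same everywhere: substrate 0.10 M
- blue: first nucleophile 7 equiv; second nucleophile 5 equiv; protic impurity 0.030 M; run made earlier
- grey: first nucleophile 11 equiv; second nucleophile 5 equiv; protic impurity 0.030 M; run made earlier
- red: first nucleophile 5 equiv; second nucleophile 10 equiv; protic impurity 0.030 M; run made earlier
- delta: first nucleophile 5.00 equiv; second nucleophile 5.00 equiv; protic impurity 0.0300 M; time 6.0 min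
- eta: first nucleophile 5.00 equiv; second nucleophile 5.00 equiv; protic impurity 0.0300 M; time 8.0 min

| run | time / min | target / % |
|---|---|---|
| blue | 0.200 | 9 |
| blue | 0.500 | 16 |
| blue | 1.00 | 27 |
| blue | 1.50 | 31 |
| blue | 2.00 | 31 |
| blue | 3.00 | 43 |
| blue | 4.00 | 50 |
| grey | 0.500 | 22 |
| grey | 1.00 | 29 |
| grey | 1.50 | 36 |
| grey | 2.00 | 39 |
| grey | 2.50 | 48 |
| grey | 3.00 | 45 |
| grey | 4.00 | 53 |
| red | 0.333 | 14 |
| red | 0.833 | 21 |
| red | 1.50 | 26 |
| red | 2.50 | 30 |
| red | 4.00 | 38 |

(standard deviation of a reading: 2 percentage points)

- on the list of suspects stand: second nucleophile + intermediate -> other capture product; second nucleophile + protic impurity -> quenched reagent; intermediate -> side product; substrate <-> dormant form; substrate <-> intermediate; first nucleophile + intermediate -> target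

- which of the two there is more of at the end, delta (other capture product / target)
- which of the two there is more of at the end, eta (other capture product / target)
- final target, as a percentage of the substrate charged, in delta
- final target, as a percentage of the substrate charged, in eta

Assuming blue and grey had the same pool, the ratio of their last readings gave 1.29 equiv. This is the rival load: the equivalents of first nucleophile at which target takes half of the captured part, with 5 equiv of second nucleophile. The target share (selectivity) is then [first nucleophile]/([first nucleophile]+load), both in equivalents. The load is a rough reading, carrying the scatter of 2 percentage points.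

Blue's share of 84.4% left a pool of 68.0% at 1.00 min and 40.8% at 4.00 min, which reads as a half-life of 4.06 min. With a share of 79.5%, I reckoned 56.4% target in delta and 63.1% in eta.

The forecast said target for delta and target for eta, with 49% and 52%, on a share of “about 0.56 at 5 and 5 equiv”; its 49% for delta lay below my 56.4%.

The flasks gave 54.3% target in delta and 61.4% in eta, against 7.29% and 8.30% of other capture product.

    second nucleophile + intermediate → other capture product (k = 7.15 L mol⁻¹ s⁻¹)
    second nucleophile + protic impurity → quenched reagent (k = 0.327 L mol⁻¹ s⁻¹)
    intermediate → side product (k = 0.579 s⁻¹)
    substrate ⇌ dormant form (K = 2.37, k = 0.0204 s⁻¹)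
    substrate ⇌ intermediate (K = 0.00100, k = 0.0128 s⁻¹)
    first nucleophile + intermediate → target (k = 52.8 L mol⁻¹ s⁻¹)

Delta's products at 6.00 min gave target a share of 86.4%, where the load of 1.29 equiv had given 79.5%. My 56.4% came near although its captured part of 70.9% stood above delta's 62.9%. In the flask like eta but with 2.00 equiv of first nucleophile, the same load gave a share of 60.8%. That flask held 43.4% target, 15.4% other capture product and 2.68% side product, a share of 70.6%.

(The numbers in the tables come from a simulation from invented constants; the scatter is artificial.)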